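**Assumptions:** the target is read from the SMILES as the (4aR,8aR) enantiomer (trans-fused, ent-labdane series). Alcohol 14 is bought as the pure E isomer. C2 of compounds 5–9 is an epimer mixture that is erased in step 5. Nothing here has been run; yields and selectivities are expectations.

## Retrosynthetic overview

1. Target 21 ⇒ B-alkyl Suzuki union at the ring-B alkene carbon (then ester cleavage) of decalin enol triflate 11 with dienyl arene 18.
2. 18 ⇒ ortho-C-alkylation of the phenoxide of methyl 4-hydroxybenzoate 13 (from 4-iodophenol and CO) with E-enynyl bromide 15, then alkyne semihydrogenation.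
3. 11 ⇒ ketone 9 ⇒ enedione 5 by reductive methylation (trans ring fusion, gem-dimethyl) and deoxygenation of the ring-A carbonyl.
4. 5 ⇒ key step: one-carbon ring expansion (ethylidene insertion with 1,2-shift) of the cyclopentanone of hydrindenedione 4 into six-membered ring B, bringing in the ring-B methyl.
5. 4 ⇒ amino-acid-catalysed Robinson annulation of 1 and 2 (sets the quaternary centre). Ring order: five-membered ring bought, ring A annulated, ring B by expansion; the arene is bought.

## Route

Step 1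
Reactants: 1 2-methylcyclopentane-1,3-dione; 2 pent-1-en-3-one
Product: 4 (7aR)-4,7a-dimethyl-2,3,7,7a-tetrahydro-1H-indene-1,5(6H)-dione, via triketone 3 (not isolated)
Conditions: Et3N (cat.), MeCN, rt; then D-phenylalanine (1.0 equiv), (1R)-(–)-camphor-10-sulfonic acid (0.5 equiv), 40 → 80 °C
Reagents that add atoms: none
Why: Michael addition followed by the amino-acid-catalysed Hajos–Parrish–Eder–Sauer–Wiechert aldol condensation (Robinson annulation); the enamine of the D-amino acid differentiates the two enantiotopic ring carbonyls and sets the quaternary centre as 7aR, the mirror image of the established L-phenylalanine outcome.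

Step 2
Reactants: 4 (7aR)-4,7a-dimethyl-2,3,7,7a-tetrahydro-1H-indene-1,5(6H)-dione
Product: 5 (8aR)-2,5,8a-trimethyl-3,4,8,8a-tetrahydronaphthalene-1,6(2H,7H)-dione (C2 epimer mixture)
Conditions: CH3CHN2 (1.5 equiv, Et2O solution), Sc(OTf)3 (5 mol %), toluene, –78 → –40 °C
Reagents that add atoms: diazoethane, CC=[N+]=[N-]
Why: Proposed new method: trivalent-scandium-catalysed Tiffeneau–Demjanov-type ethylidene insertion (diazoalkane carbonyl homologation) on a Hajos–Parrish-type enedione, a polycarbonyl α-quaternary cyclopentanone on which it has not been shown; Sc(OTf)3 activates the non-conjugated cyclopentanone carbonyl (the vinylogous enone carbonyl is a much poorer electrophile and its tetrasubstituted C=C resists dipolar cycloaddition), diazoethane adds, and in the diazonium betaine the unhindered C2 methylene migrates antiperiplanar to N2 because the rotamer needed for migration of the quaternary carbon forces the methyl gauche to it, so the five-membered ring becomes ring B with the new CH(CH3) carbon next to the ketone; the 2,2,6-trisubstituted cyclohexanone formed is too hindered for a second insertion, and the new C2 centre is inconsequential; closest known reaction types: Lewis-acid-catalysed ring expansion of simple cycloalkanones with diazoalkanes and D-homoannulation of 17-oxo steroids with diazo compounds.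

Step 3
Reactants: 5 (8aR)-2,5,8a-trimethyl-3,4,8,8a-tetrahydronaphthalene-1,6(2H,7H)-dione
Product: 7 (4aR,8aR)-2,5,5,8a-tetramethyl-3,4,4a,7,8,8a-hexahydronaphthalene-1,6(2H,5H)-dione (C2 epimer mixture), via lithium enolate 6 (not isolated)
Conditions: Li (2.2 equiv), NH3(l)/THF, H2O (1.0 equiv), –78 °C; then MeI (5 equiv), –78 → –33 °C; NH4Cl
Reagents that add atoms: iodomethane, CI
Why: Stork reductive alkylation: dissolving-metal reduction of the enone gives the trans-fused lithium enolate by axial protonation at C4a anti to the angular methyl (this sets 4aR), and regiospecific C-methylation of that enolate builds the gem-dimethyl carbon; with only 2.2 equiv of lithium the hindered, non-conjugated C1 ketone should survive.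

Step 4
Reactants: 7 (4aR,8aR)-2,5,5,8a-tetramethyl-3,4,4a,7,8,8a-hexahydronaphthalene-1,6(2H,5H)-dione
Product: 9 (4aR,8aR)-2,5,5,8a-tetramethyloctahydronaphthalen-1(2H)-one (C2 epimer mixture), via C6 tosylhydrazone 8 (not isolated)
Conditions: TsNHNH2 (1.1 equiv), TsOH (cat.), THF, 65 °C; then catecholborane (2.5 equiv), 0 °C → rt; then NaOAc·3H2O, 65 °C
Reagents that add atoms: none
Why: Caglioti–Kabalka tosylhydrazone reduction (a mild Wolff–Kishner-type deoxygenation): the hydrazone forms only at C6 because the C1 carbonyl is flanked by a quaternary and a tertiary carbon, and hydride addition, sulfinate loss and N2 extrusion leave CH2 without touching a stereocentre.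

Step 5
Reactants: 9 (4aR,8aR)-2,5,5,8a-tetramethyloctahydronaphthalen-1(2H)-one
Product: 11 (4aR,8aR)-2,5,5,8a-tetramethyl-3,4,4a,5,6,7,8,8a-octahydronaphthalen-1-yl trifluoromethanesulfonate, via potassium enolate 10 (not isolated)
Conditions: KN(SiMe3)2 (1.3 equiv), THF, –78 → 0 °C; then PhNTf2 (1.4 equiv), –78 °C → rt; NH4Cl
Reagents that add atoms: N-phenylbis(trifluoromethanesulfonimide), O=S(=O)(N(c1ccccc1)S(=O)(=O)C(F)(F)F)C(F)(F)F
Why: Enolate O-triflation: the ketone has a single enolisable position (C2–H), so the tetrasubstituted enol triflate forms with the C1=C2 double bond fixed in place and the C2 epimers converge (precedent: 2,2,6-trimethylcyclohexanone).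

Step 6
Reactants: 12 4-iodophenol
Product: 13 methyl 4-hydroxybenzoate
Conditions: CO (1 atm), Pd(OAc)2 (2 mol %), PPh3 (4 mol %), Et3N (2 equiv), MeOH, 65 °C
Reagents that add atoms: carbon monoxide, [C-]#[O+]; methanol, CO
Why: Palladium-catalysed methoxycarbonylation of an aryl iodide (Heck carbonylation), which tolerates the free phenol and puts the carboxyl carbon para to the hydroxyl group.

Step 7
Reactants: 14 (2E)-3-methylpent-2-en-4-yn-1-ol
Product: 15 (3E)-5-bromo-3-methylpent-3-en-1-yne
Conditions: PBr3 (0.4 equiv), Et2O, –20 → 0 °C; used at once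
Reagents that add atoms: phosphorus tribromide, BrP(Br)Br
Why: SN2-type bromination of a primary allylic alcohol with PBr3 at low temperature, which keeps the E geometry of the trisubstituted alkene.

Step 8
Reactants: 13 methyl 4-hydroxybenzoate; 15 (3E)-5-bromo-3-methylpent-3-en-1-yne
Product: 17 methyl 4-hydroxy-3-[(2E)-3-methylpent-2-en-4-yn-1-yl]benzoate, via sodium phenoxide 16 (not isolated)
Conditions: NaH (1.0 equiv), toluene, rt; then 15 (1.2 equiv), 50 °C
Reagents that add atoms: none
Why: ortho-C-alkylation of a sodium phenoxide in a non-polar solvent (the tight ion pair shields oxygen) by SN2 attack on the primary allylic bromide; the para position is blocked and the alkene geometry is untouched, and a modest yield beside the separable O-alkyl ether is expected, as is usual for C-prenylation of 4-hydroxybenzoates.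

Step 9
Reactants: 17 methyl 4-hydroxy-3-[(2E)-3-methylpent-2-en-4-yn-1-yl]benzoate
Product: 18 methyl 4-hydroxy-3-[(2E)-3-methylpenta-2,4-dien-1-yl]benzoate
Conditions: H2 (1 atm, 1.0 equiv uptake), Pd/CaCO3 poisoned with Pb(OAc)2, quinoline, EtOAc, 0 °C
Reagents that add atoms: none
Why: Lindlar-type semihydrogenation reduces the terminal alkyne to a vinyl group and stops at the diene, leaving the trisubstituted E alkene, ester and phenol untouched.

Step 10
Reactants: 18 methyl 4-hydroxy-3-[(2E)-3-methylpenta-2,4-dien-1-yl]benzoate; 11 (4aR,8aR)-2,5,5,8a-tetramethyl-3,4,4a,5,6,7,8,8a-octahydronaphthalen-1-yl trifluoromethanesulfonate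
Product: 21 4-hydroxy-3-[(2E)-3-methyl-5-[(4aR,8aR)-2,5,5,8a-tetramethyl-3,4,4a,5,6,7,8,8a-octahydronaphthalen-1-yl]pent-2-en-1-yl]benzoic acid, via bis-borane 19 (not isolated), via methyl ester 20 (not isolated)
Conditions: 9-BBN-H (2.3 equiv), THF, 0 °C → rt; then 11 (0.9 equiv), Pd(dppf)Cl2 (5 mol %), AsPh3 (10 mol %), K3PO4 (3 M aq), 60 °C; then LiOH, MeOH/H2O, 65 °C; then 1 M HCl to pH 3–4 at 0 °C
Reagents that add atoms: lithium hydroxide, [Li+].[OH-]
Why: Anti-Markovnikov hydroboration of the terminal vinyl group by 9-BBN (one further equivalent is taken up by the phenol), B-alkyl Suzuki–Miyaura coupling of the primary alkylborane with the hindered enol triflate (precedent: 2,6,6-trimethylcyclohexenyl triflate) and saponification in the same flask; the tetrasubstituted ring alkene is placed by the triflate and neither stereocentre nor the E alkene is touched.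

## Compound list

1 | 2-methylcyclopentane-1,3-dione | CC1C(=O)CCC1=O | starting material
2 | pent-1-en-3-one (ethyl vinyl ketone) | CCC(=O)C=C | starting material
3 | 2-methyl-2-(3-oxopentyl)cyclopentane-1,3-dione | CCC(=O)CCC1(C)C(=O)CCC1=O | intermediate
4 | (7aR)-4,7a-dimethyl-2,3,7,7a-tetrahydro-1H-indene-1,5(6H)-dione | O=C1[C@]2(C)CCC(=O)C(C)=C2CC1 | intermediate
5 | (8aR)-2,5,8a-trimethyl-3,4,8,8a-tetrahydronaphthalene-1,6(2H,7H)-dione (C2 epimer mixture) | CC1C(=O)[C@]2(C)CCC(=O)C(C)=C2CC1 | intermediate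
6 | lithium (4aR,8aR)-1,4a,6-trimethyl-5-oxo-3,4,4a,5,6,7,8,8a-octahydronaphthalen-2-olate (C6 epimer mixture) | CC1C(=O)[C@]2(C)CCC([O-])=C(C)[C@H]2CC1.[Li+] | intermediate
7 | (4aR,8aR)-2,5,5,8a-tetramethyl-3,4,4a,7,8,8a-hexahydronaphthalene-1,6(2H,5H)-dione (C2 epimer mixture) | CC1C(=O)[C@]2(C)CCC(=O)C(C)(C)[C@H]2CC1 | intermediate
8 | (4aR,8aR)-2,5,5,8a-tetramethyl-6-[2-(4-methylbenzenesulfonyl)hydrazinylidene]octahydronaphthalen-1(2H)-one (C2 epimer mixture) | CC1C(=O)[C@]2(C)CCC(=NNS(=O)(=O)c3ccc(C)cc3)C(C)(C)[C@H]2CC1 | intermediate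
9 | (4aR,8aR)-2,5,5,8a-tetramethyloctahydronaphthalen-1(2H)-one (C2 epimer mixture) | CC1C(=O)[C@]2(C)CCCC(C)(C)[C@H]2CC1 | intermediate
10 | potassium (4aR,8aR)-2,5,5,8a-tetramethyl-3,4,4a,5,6,7,8,8a-octahydronaphthalen-1-olate | CC1=C([O-])[C@]2(C)CCCC(C)(C)[C@H]2CC1.[K+] | intermediate
11 | (4aR,8aR)-2,5,5,8a-tetramethyl-3,4,4a,5,6,7,8,8a-octahydronaphthalen-1-yl trifluoromethanesulfonate | CC1=C(OS(=O)(=O)C(F)(F)F)[C@]2(C)CCCC(C)(C)[C@H]2CC1 | intermediate
12 | 4-iodophenol | Oc1ccc(I)cc1 | starting material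
13 | methyl 4-hydroxybenzoate | COC(=O)c1ccc(O)cc1 | intermediate
14 | (2E)-3-methylpent-2-en-4-yn-1-ol | C#C/C(C)=C/CO | starting material
15 | (3E)-5-bromo-3-methylpent-3-en-1-yne | C#C/C(C)=C/CBr | intermediate
16 | sodium 4-(methoxycarbonyl)phenolate | COC(=O)c1ccc([O-])cc1.[Na+] | intermediate
17 | methyl 4-hydroxy-3-[(2E)-3-methylpent-2-en-4-yn-1-yl]benzoate | C#C/C(C)=C/Cc1cc(C(=O)OC)ccc1O | intermediate
18 | methyl 4-hydroxy-3-[(2E)-3-methylpenta-2,4-dien-1-yl]benzoate | C=C/C(C)=C/Cc1cc(C(=O)OC)ccc1O | intermediate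
19 | methyl 4-[(9-borabicyclo[3.3.1]nonan-9-yl)oxy]-3-[(2E)-5-(9-borabicyclo[3.3.1]nonan-9-yl)-3-methylpent-2-en-1-yl]benzoate | B1(CC/C(C)=C/Cc2cc(C(=O)OC)ccc2OB2C3CCCC2CCC3)C2CCCC1CCC2 | intermediate
20 | methyl 4-hydroxy-3-[(2E)-3-methyl-5-[(4aR,8aR)-2,5,5,8a-tetramethyl-3,4,4a,5,6,7,8,8a-octahydronaphthalen-1-yl]pent-2-en-1-yl]benzoate | CC1=C(CC/C(C)=C/Cc2cc(C(=O)OC)ccc2O)[C@]2(C)CCCC(C)(C)[C@H]2CC1 | intermediate
21 | 4-hydroxy-3-[(2E)-3-methyl-5-[(4aR,8aR)-2,5,5,8a-tetramethyl-3,4,4a,5,6,7,8,8a-octahydronaphthalen-1-yl]pent-2-en-1-yl]benzoic acid | CC1=C(CC/C(C)=C/Cc2cc(C(=O)O)ccc2O)[C@]2(C)CCCC(C)(C)[C@H]2CC1 | target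

## Step count and risks

Total step count: 10. Longest linear sequence: 6 (steps 1, 2, 3, 4, 5, 10).

The three steps most likely to fail:

**Step 2 (the proposed new ring expansion).** Risks are attack at the enone, migration of the quaternary carbon, or decomposition of diazoethane by the Lewis acid. The fallback uses known chemistry, sets out from 4 and comes back at 5. Ring expansion with ethyl diazoacetate and BF3·OEt2 in CH2Cl2 at 0 °C inserts the ester-bearing carbon on the methylene side and gives the β-keto ester ethyl (8aR)-5,8a-dimethyl-1,6-dioxo-1,2,3,4,6,7,8,8a-octahydronaphthalene-2-carboxylate F1. C-methylation of this β-keto ester with MeI and K2CO3 in acetone gives ethyl (8aR)-2,5,8a-trimethyl-1,6-dioxo-1,2,3,4,6,7,8,8a-octahydronaphthalene-2-carboxylate F2. Acid hydrolysis with decarboxylation (6 M HCl, AcOH, 100 °C) then gives 5. The methyl is brought in by enolate alkylation instead of by the diazoalkane.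

**Step 3 (chemoselective reductive methylation).** Risks are partial reduction of the C1 ketone by lithium or methylation at C2. The fallback avoids dissolving metal, sets out from 5 and comes back at 9. Deconjugative methylation of the enone with tBuOK and MeI in tBuOH gives (8aR)-2,5,5,8a-tetramethyl-3,5,8,8a-tetrahydronaphthalene-1,6(2H,7H)-dione F3. Its C6 tosylhydrazone (8aR)-2,5,5,8a-tetramethyl-6-[2-(4-methylbenzenesulfonyl)hydrazinylidene]-3,5,6,7,8,8a-hexahydronaphthalen-1(2H)-one F4 is formed and reduced with catecholborane and NaOAc·3H2O as in step 4 to the alkene (8aR)-2,5,5,8a-tetramethyl-3,5,6,7,8,8a-hexahydronaphthalen-1(2H)-one F5. Hydrogenation (H2, 4 atm, Pd/C, EtOAc) from the face opposite the angular methyl gives trans-fused 9.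

**Step 10 (coupling at the hindered triflate next to a quaternary carbon).** Risks are slow oxidative addition and transmetalation, and protodeboronation. The fallback makes the same bond from the alkyne, sets out from 11 and 17 and comes back at 20. Sonogashira coupling (Pd(PPh3)4, CuI, Et3N, DMF, 50 °C) gives the dienyne methyl 4-hydroxy-3-[(2E)-3-methyl-5-[(4aR,8aR)-2,5,5,8a-tetramethyl-3,4,4a,5,6,7,8,8a-octahydronaphthalen-1-yl]pent-2-en-4-yn-1-yl]benzoate F6. Diimide from 2-nitrobenzenesulfonohydrazide and Et3N in CH2Cl2 should saturate the triple bond while sparing the tri- and tetrasubstituted alkenes, giving 20. Compound 20 is then isolated and saponified (LiOH, MeOH/H2O, 65 °C) to 21.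

## Further compounds

F1 | step 2 | ethyl (8aR)-5,8a-dimethyl-1,6-dioxo-1,2,3,4,6,7,8,8a-octahydronaphthalene-2-carboxylate | CCOC(=O)C1C(=O)[C@]2(C)CCC(=O)C(C)=C2CC1
F2 | step 2 | ethyl (8aR)-2,5,8a-trimethyl-1,6-dioxo-1,2,3,4,6,7,8,8a-octahydronaphthalene-2-carboxylate | CCOC(=O)C1(C)C(=O)[C@]2(C)CCC(=O)C(C)=C2CC1
F3 | step 3 | (8aR)-2,5,5,8a-tetramethyl-3,5,8,8a-tetrahydronaphthalene-1,6(2H,7H)-dione | CC1C(=O)[C@]2(C)CCC(=O)C(C)(C)C2=CC1
F4 | step 3 | (8aR)-2,5,5,8a-tetramethyl-6-[2-(4-methylbenzenesulfonyl)hydrazinylidene]-3,5,6,7,8,8a-hexahydronaphthalen-1(2H)-one | CC1C(=O)[C@]2(C)CCC(=NNS(=O)(=O)c3ccc(C)cc3)C(C)(C)C2=CC1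
F5 | step 3 | (8aR)-2,5,5,8a-tetramethyl-3,5,6,7,8,8a-hexahydronaphthalen-1(2H)-one | CC1C(=O)[C@]2(C)CCCC(C)(C)C2=CC1
F6 | step 10 | methyl 4-hydroxy-3-[(2E)-3-methyl-5-[(4aR,8aR)-2,5,5,8a-tetramethyl-3,4,4a,5,6,7,8,8a-octahydronaphthalen-1-yl]pent-2-en-4-yn-1-yl]benzoate | CC1=C(C#C/C(C)=C/Cc2cc(C(=O)OC)ccc2O)[C@]2(C)CCCC(C)(C)[C@H]2CC1
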